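**Strategy.** With the main chain numbered C1–C24 from the left isopropenyl CH2, each oxirane (O/C10/C11 and O/C14/C15) is read as a methyl ketone flanked by a C–Cl stereocentre. Everything rests on the C9–C10 disconnection: the thirteen-carbon left-chain Grignard reagent adds to the C10 carbonyl of an (R)-α-chloro methyl ketone that already carries the C14–C15 oxirane and the right-hand chain. In one operation this Cornforth-controlled addition forms C9–C10 and sets C10 from C11, and the alkoxide then closes the oxirane O/C10/C11 by displacing chloride. Both chains are grown iteratively from the two antipodes of α-methyl-γ-butyrolactone.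

Key step: step 23

Assumption (remark on the chemistry): Ru–(S)-BINAP is taken to give the (R)-lactone 2, Ru–(R)-BINAP the (S)-lactone 3, and the (5R)-imidazolidinone the (R)-α-chloro aldehydes; each sense is to be confirmed by the sign of rotation before use, and the antipodal catalyst is used if it proves opposite.

**Route**

Step 1
Reactants: 1 3-methylideneoxolan-2-one (α-methylene-γ-butyrolactone)
Product: 2 (R)-3-methyloxolan-2-one
Conditions: H2 (100 atm), Ru(OAc)2[(S)-BINAP] (0.5 mol%), CH2Cl2, 50 °C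
Reagents that add atoms: none
Why: Noyori-type asymmetric hydrogenation of an exocyclic α-methylene lactone, in which the lactone carbonyl anchors the substrate on the BINAP–Ru centre so that H2 should be delivered to one face of C=C and set C3.

Step 2
Reactants: 1 3-methylideneoxolan-2-one
Product: 3 (S)-3-methyloxolan-2-one
Conditions: H2 (100 atm), Ru(OAc)2[(R)-BINAP] (0.5 mol%), CH2Cl2, 50 °C
Reagents that add atoms: none
Why: The same asymmetric hydrogenation with the antipodal ligand should deliver H2 to the opposite face and give the enantiomeric lactone.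

Step 3
Reactants: 2 (R)-3-methyloxolan-2-one
Product: 4 (R)-5-hydroxy-3-methylpentan-2-one
Conditions: MeLi (1.05 equiv), Et2O, −78 °C; aq NH4Cl
Reagents that add atoms: methyllithium, [Li]C
Why: Acyl substitution of a γ-lactone by an organolithium reagent, whose tetrahedral lithium lactolate should persist at −78 °C and so stop the addition at the ketone without touching the α-stereocentre.

Step 4
Reactants: 4 (R)-5-hydroxy-3-methylpentan-2-one
Product: 5 (R)-3,4-dimethylpent-4-en-1-ol
Conditions: Ph3PCH3Br (2.5 equiv), KOt-Bu (2.4 equiv), THF, 0 °C → rt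
Reagents that add atoms: methyltriphenylphosphonium bromide, C[P+](c1ccccc1)(c1ccccc1)c1ccccc1.[Br-]
Why: Wittig methylenation of a methyl ketone with excess non-stabilised ylide, in which carbonyl addition should outrun deprotonation of the hindered tertiary α-CH so that C3 is kept.

Step 5
Reactants: 5 (R)-3,4-dimethylpent-4-en-1-ol
Product: 6 (R)-5-iodo-2,3-dimethylpent-1-ene
Conditions: I2, PPh3, imidazole, CH2Cl2, 0 °C → rt
Reagents that add atoms: iodine, II
Why: Appel-type (Garegg–Samuelsson) iodination of a primary alcohol through its alkoxyphosphonium salt, an SN2 displacement at CH2 that leaves the alkene and the stereocentre alone.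

Step 6
Reactants: 3 (S)-3-methyloxolan-2-one
Product: 7 (S)-5-hydroxy-3-methylpentan-2-one
Conditions: MeLi (1.05 equiv), Et2O, −78 °C; aq NH4Cl
Reagents that add atoms: methyllithium, [Li]C
Why: Acyl substitution of the lactone by MeLi as in step 3, stopped at the ketone by the stable lithium lactolate.

Step 7
Reactants: 7 (S)-5-hydroxy-3-methylpentan-2-one
Product: 8 (S)-3,4-dimethylpent-4-en-1-ol
Conditions: Ph3PCH3Br (2.5 equiv), KOt-Bu (2.4 equiv), THF, 0 °C → rt
Reagents that add atoms: methyltriphenylphosphonium bromide, C[P+](c1ccccc1)(c1ccccc1)c1ccccc1.[Br-]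
Why: Wittig methylenation as in step 4, with retention of the α-stereocentre expected for the same reason.

Step 8
Reactants: 8 (S)-3,4-dimethylpent-4-en-1-ol
Product: 9 (S)-5-iodo-2,3-dimethylpent-1-ene
Conditions: I2, PPh3, imidazole, CH2Cl2, 0 °C → rt
Reagents that add atoms: iodine, II
Why: Appel-type iodination of the primary alcohol as in step 5.

Step 9
Reactants: 6 (R)-5-iodo-2,3-dimethylpent-1-ene; 2 (R)-3-methyloxolan-2-one
Product: 11 (3R,7R)-1-hydroxy-3,7,8-trimethylnon-8-en-4-one, via alkyllithium 10 (not isolated)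
Conditions: 6, t-BuLi (2.0 equiv), Et2O–pentane, −78 °C; then 2, −78 → −40 °C; aq NH4Cl
Reagents that add atoms: none
Why: Lithium–iodine exchange gives a 4-pentenyl-type alkyllithium with no favourable cyclisation mode, and its acyl substitution on the lactone (as in step 3) should stop at the ketone, both stereocentres being carried in unchanged from 6 and 2.

Step 10
Reactants: 11 (3R,7R)-1-hydroxy-3,7,8-trimethylnon-8-en-4-one
Product: 12 (3R,7R)-3,7,8-trimethyl-4-methylidenenon-8-en-1-ol
Conditions: Ph3PCH3Br (2.5 equiv), KOt-Bu (2.4 equiv), THF, 0 °C → rt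
Reagents that add atoms: methyltriphenylphosphonium bromide, C[P+](c1ccccc1)(c1ccccc1)c1ccccc1.[Br-]
Why: Wittig methylenation of the ketone flanked by the C3 stereocentre, where addition of the ylide should again be faster than enolisation toward the tertiary α-carbon.

Step 11
Reactants: 12 (3R,7R)-3,7,8-trimethyl-4-methylidenenon-8-en-1-ol
Product: 13 (3R,7R)-9-iodo-2,3,7-trimethyl-6-methylidenenon-1-ene
Conditions: I2, PPh3, imidazole, CH2Cl2, 0 °C → rt
Reagents that add atoms: iodine, II
Why: Appel-type iodination of the primary alcohol, inert toward the two 1,1-disubstituted alkenes.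

Step 12
Reactants: 9 (S)-5-iodo-2,3-dimethylpent-1-ene; 2 (R)-3-methyloxolan-2-one
Product: 15 (3R,7S)-1-hydroxy-3,7,8-trimethylnon-8-en-4-one, via alkyllithium 14 (not isolated)
Conditions: 9, t-BuLi (2.0 equiv), Et2O–pentane, −78 °C; then 2, −78 → −40 °C; aq NH4Cl
Reagents that add atoms: none
Why: Lithium–iodine exchange and lactone opening as in step 9, now pairing the (S)-terminal unit with the (R)-lactone.

Step 13
Reactants: 15 (3R,7S)-1-hydroxy-3,7,8-trimethylnon-8-en-4-one
Product: 16 (3R,7S)-3,7,8-trimethyl-4-methylidenenon-8-en-1-ol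
Conditions: Ph3PCH3Br (2.5 equiv), KOt-Bu (2.4 equiv), THF, 0 °C → rt
Reagents that add atoms: methyltriphenylphosphonium bromide, C[P+](c1ccccc1)(c1ccccc1)c1ccccc1.[Br-]
Why: Wittig methylenation as in step 10.

Step 14
Reactants: 16 (3R,7S)-3,7,8-trimethyl-4-methylidenenon-8-en-1-ol
Product: 17 (3S,7R)-9-iodo-2,3,7-trimethyl-6-methylidenenon-1-ene
Conditions: I2, PPh3, imidazole, CH2Cl2, 0 °C → rt
Reagents that add atoms: iodine, II
Why: Appel-type iodination as in step 11.

Step 15
Reactants: 18 methyl 6-oxohexanoate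
Product: 19 methyl (R)-5-chloro-6-oxohexanoate
Conditions: (5R)-5-benzyl-2,2,3-trimethylimidazolidin-4-one·TFA (10 mol%), 2,3,4,5,6,6-hexachlorocyclohexa-2,4-dien-1-one (1.2 equiv), acetone, −30 °C; crude product used at once
Reagents that add atoms: 2,3,4,5,6,6-hexachlorocyclohexa-2,4-dien-1-one, O=C1C(Cl)=C(Cl)C(Cl)=C(Cl)C1(Cl)Cl
Why: Enamine-catalysed α-chlorination of an aldehyde, in which the benzyl group of the imidazolidinone screens one face of the E-enamine so that the quinone should deliver Cl+ to the open face and set (R)-C5.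

Step 16
Reactants: 19 methyl (R)-5-chloro-6-oxohexanoate
Product: 20 methyl (5R)-5-chloro-6-hydroxyheptanoate (both C6 epimers)
Conditions: MeMgBr (1.1 equiv), Et2O, −78 °C; aq NH4Cl
Reagents that add atoms: methylmagnesium bromide, C[Mg]Br
Why: Grignard 1,2-addition to the aldehyde, far faster at −78 °C than attack on the methyl ester; the new carbinol centre is of no consequence because step 17 oxidises it.

Step 17
Reactants: 20 methyl (5R)-5-chloro-6-hydroxyheptanoate
Product: 21 methyl (R)-5-chloro-6-oxoheptanoate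
Conditions: Dess–Martin periodinane (1.3 equiv), NaHCO3, CH2Cl2, 0 °C → rt
Reagents that add atoms: none
Why: Dess–Martin oxidation under buffered, non-basic conditions should give the α-chloro ketone without enolisation of the C5–Cl stereocentre.

Step 18
Reactants: 17 (3S,7R)-9-iodo-2,3,7-trimethyl-6-methylidenenon-1-ene; 21 methyl (R)-5-chloro-6-oxoheptanoate
Product: 25 methyl 4-{(2S,3S)-3-methyl-3-[(3R,7S)-3,7,8-trimethyl-4-methylidenenon-8-en-1-yl]oxiran-2-yl}butanoate, via alkyllithium 22 (not isolated), via alkylmagnesium bromide 23 (not isolated), via chlorohydrin 24 (not isolated)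
Conditions: 17, t-BuLi (2.0 equiv), Et2O, −78 °C; MgBr2·OEt2 (1.1 equiv); then 21, THF, −78 °C; then MeOH, K2CO3, −78 °C → rt
Reagents that add atoms: none
Why: Cornforth chlorohydrin–oxirane synthesis, in which the Grignard reagent adds to the ketone (much faster than to the ester at −78 °C) from the C–H side of the conformer with C–Cl anti to C=O and the alkoxide then displaces chloride with inversion, so that the (R)-chloride should give the (2S,3S)-oxirane with the two chains trans.

Step 19
Reactants: 25 methyl 4-{(2S,3S)-3-methyl-3-[(3R,7S)-3,7,8-trimethyl-4-methylidenenon-8-en-1-yl]oxiran-2-yl}butanoate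
Product: 26 4-{(2S,3S)-3-methyl-3-[(3R,7S)-3,7,8-trimethyl-4-methylidenenon-8-en-1-yl]oxiran-2-yl}butanal
Conditions: DIBAL-H (1.1 equiv), CH2Cl2, −78 °C; MeOH, aq Rochelle salt
Reagents that add atoms: none
Why: Partial reduction of a methyl ester, whose aluminium hemiacetal is stable at −78 °C and releases the aldehyde only on work-up, while oxirane and alkenes are inert to DIBAL-H at this temperature.

Step 20
Reactants: 26 4-{(2S,3S)-3-methyl-3-[(3R,7S)-3,7,8-trimethyl-4-methylidenenon-8-en-1-yl]oxiran-2-yl}butanal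
Product: 27 (2R)-2-chloro-4-{(2S,3S)-3-methyl-3-[(3R,7S)-3,7,8-trimethyl-4-methylidenenon-8-en-1-yl]oxiran-2-yl}butanal
Conditions: (5R)-5-benzyl-2,2,3-trimethylimidazolidin-4-one·TFA (10 mol%), 2,3,4,5,6,6-hexachlorocyclohexa-2,4-dien-1-one (1.2 equiv), acetone, −30 °C; crude product used at once
Reagents that add atoms: 2,3,4,5,6,6-hexachlorocyclohexa-2,4-dien-1-one, O=C1C(Cl)=C(Cl)C(Cl)=C(Cl)C1(Cl)Cl
Why: The same enamine-catalysed α-chlorination as in step 15, in which the catalyst and not the remote oxirane should control the face of attack and give the (R)-chloride.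

Step 21
Reactants: 27 (2R)-2-chloro-4-{(2S,3S)-3-methyl-3-[(3R,7S)-3,7,8-trimethyl-4-methylidenenon-8-en-1-yl]oxiran-2-yl}butanal
Product: 28 (3R)-3-chloro-5-{(2S,3S)-3-methyl-3-[(3R,7S)-3,7,8-trimethyl-4-methylidenenon-8-en-1-yl]oxiran-2-yl}pentan-2-ol (both C2 epimers)
Conditions: MeMgBr (1.2 equiv), Et2O, −78 °C; aq NH4Cl
Reagents that add atoms: methylmagnesium bromide, C[Mg]Br
Why: Grignard 1,2-addition to the aldehyde at −78 °C, where the trisubstituted oxirane is not attacked; the carbinol configuration is irrelevant because step 22 oxidises it.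

Step 22
Reactants: 28 (3R)-3-chloro-5-{(2S,3S)-3-methyl-3-[(3R,7S)-3,7,8-trimethyl-4-methylidenenon-8-en-1-yl]oxiran-2-yl}pentan-2-ol
Product: 29 (3R)-3-chloro-5-{(2S,3S)-3-methyl-3-[(3R,7S)-3,7,8-trimethyl-4-methylidenenon-8-en-1-yl]oxiran-2-yl}pentan-2-one
Conditions: Dess–Martin periodinane (1.3 equiv), NaHCO3, CH2Cl2, 0 °C → rt
Reagents that add atoms: none
Why: Buffered Dess–Martin oxidation should give the α-chloro methyl ketone without acid opening of the oxirane and without epimerisation at C–Cl.

Step 23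
Reactants: 13 (3R,7R)-9-iodo-2,3,7-trimethyl-6-methylidenenon-1-ene; 29 (3R)-3-chloro-5-{(2S,3S)-3-methyl-3-[(3R,7S)-3,7,8-trimethyl-4-methylidenenon-8-en-1-yl]oxiran-2-yl}pentan-2-one
Product: 33 (3R,7R,10S,11S,14S,15S,18R,22S)-10,11:14,15-diepoxy-2,3,7,10,15,18,22,23-octamethyl-6,19-dimethylidenetetracosa-1,23-diene, via alkyllithium 30 (not isolated), via alkylmagnesium bromide 31 (not isolated), via chlorohydrin 32 (not isolated)
Conditions: 13, t-BuLi (2.0 equiv), Et2O, −78 °C; MgBr2·OEt2 (1.1 equiv); then 29, THF, −78 °C; then MeOH, K2CO3, −78 °C → rt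
Reagents that add atoms: none
Why: The Grignard reagent 31 attacks the C10 carbonyl of 29 in the Cornforth–Evans conformation, in which the C11–Cl and C10=O dipoles are antiperiplanar, and approaches past C11–H and not past the C12 chain, which should give the (10S,11R)-chlorohydrin 32. The closest known reaction type is the Cornforth chlorohydrin route to trisubstituted oxiranes by low-temperature addition of Grignard reagents to α-chloro ketones. Methanolic K2CO3 then closes the oxirane O/C10/C11 from the tertiary alkoxide by a 3-exo-tet intramolecular Williamson displacement with inversion at C11, so that (R)-C11–Cl becomes (S)-C11–O. The new stereocentre C10 is controlled by C11 (1,2-induction), which itself comes from the catalyst of step 20, and the trans relation of C9 and C12 on the ring follows from the addition geometry. The step needs attack at the ketone in preference to the C14–C15 oxirane and addition in preference to deprotonation at C11, which the magnesium reagent at −78 °C and the methanol quench before warming should secure. Any bromohydrin formed from the existing oxirane by MgBr2 would be re-closed by the same base with net retention.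

**Compound list**

1 | 3-methylideneoxolan-2-one | C=C1CCOC1=O | starting material
2 | (R)-3-methyloxolan-2-one | C[C@@H]1CCOC1=O | intermediate
3 | (S)-3-methyloxolan-2-one | C[C@H]1CCOC1=O | intermediate
4 | (R)-5-hydroxy-3-methylpentan-2-one | CC(=O)[C@H](C)CCO | intermediate
5 | (R)-3,4-dimethylpent-4-en-1-ol | C=C(C)[C@H](C)CCO | intermediate
6 | (R)-5-iodo-2,3-dimethylpent-1-ene | C=C(C)[C@H](C)CCI | intermediate
7 | (S)-5-hydroxy-3-methylpentan-2-one | CC(=O)[C@@H](C)CCO | intermediate
8 | (S)-3,4-dimethylpent-4-en-1-ol | C=C(C)[C@@H](C)CCO | intermediate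
9 | (S)-5-iodo-2,3-dimethylpent-1-ene | C=C(C)[C@@H](C)CCI | intermediate
10 | [(R)-3,4-dimethylpent-4-en-1-yl]lithium | C=C(C)[C@H](C)CC[Li] | intermediate (not isolated)
11 | (3R,7R)-1-hydroxy-3,7,8-trimethylnon-8-en-4-one | C=C(C)[C@H](C)CCC(=O)[C@H](C)CCO | intermediate
12 | (3R,7R)-3,7,8-trimethyl-4-methylidenenon-8-en-1-ol | C=C(C)[C@H](C)CCC(=C)[C@H](C)CCO | intermediate
13 | (3R,7R)-9-iodo-2,3,7-trimethyl-6-methylidenenon-1-ene | C=C(C)[C@H](C)CCC(=C)[C@H](C)CCI | intermediate
14 | [(S)-3,4-dimethylpent-4-en-1-yl]lithium | C=C(C)[C@@H](C)CC[Li] | intermediate (not isolated)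
15 | (3R,7S)-1-hydroxy-3,7,8-trimethylnon-8-en-4-one | C=C(C)[C@@H](C)CCC(=O)[C@H](C)CCO | intermediate
16 | (3R,7S)-3,7,8-trimethyl-4-methylidenenon-8-en-1-ol | C=C(C)[C@@H](C)CCC(=C)[C@H](C)CCO | intermediate
17 | (3S,7R)-9-iodo-2,3,7-trimethyl-6-methylidenenon-1-ene | C=C(C)[C@@H](C)CCC(=C)[C@H](C)CCI | intermediate
18 | methyl 6-oxohexanoate | COC(=O)CCCCC=O | starting material
19 | methyl (R)-5-chloro-6-oxohexanoate | COC(=O)CCC[C@@H](Cl)C=O | intermediate
20 | methyl (5R)-5-chloro-6-hydroxyheptanoate | COC(=O)CCC[C@@H](Cl)C(C)O | intermediate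
21 | methyl (R)-5-chloro-6-oxoheptanoate | COC(=O)CCC[C@@H](Cl)C(C)=O | intermediate
22 | [(3R,7S)-3,7,8-trimethyl-4-methylidenenon-8-en-1-yl]lithium | C=C(C)[C@@H](C)CCC(=C)[C@H](C)CC[Li] | intermediate (not isolated)
23 | bromo[(3R,7S)-3,7,8-trimethyl-4-methylidenenon-8-en-1-yl]magnesium | C=C(C)[C@@H](C)CCC(=C)[C@H](C)CC[Mg]Br | intermediate (not isolated)
24 | methyl (5R,6S,9R,13S)-5-chloro-6-hydroxy-6,9,13,14-tetramethyl-10-methylidenepentadec-14-enoate | COC(=O)CCC[C@@H](Cl)[C@@](C)(O)CC[C@@H](C)C(=C)CC[C@H](C)C(=C)C | intermediate (not isolated)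
25 | methyl 4-{(2S,3S)-3-methyl-3-[(3R,7S)-3,7,8-trimethyl-4-methylidenenon-8-en-1-yl]oxiran-2-yl}butanoate | COC(=O)CCC[C@@H]1O[C@@]1(C)CC[C@@H](C)C(=C)CC[C@H](C)C(=C)C | intermediate
26 | 4-{(2S,3S)-3-methyl-3-[(3R,7S)-3,7,8-trimethyl-4-methylidenenon-8-en-1-yl]oxiran-2-yl}butanal | O=CCCC[C@@H]1O[C@@]1(C)CC[C@@H](C)C(=C)CC[C@H](C)C(=C)C | intermediate
27 | (2R)-2-chloro-4-{(2S,3S)-3-methyl-3-[(3R,7S)-3,7,8-trimethyl-4-methylidenenon-8-en-1-yl]oxiran-2-yl}butanal | O=C[C@H](Cl)CC[C@@H]1O[C@@]1(C)CC[C@@H](C)C(=C)CC[C@H](C)C(=C)C | intermediate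
28 | (3R)-3-chloro-5-{(2S,3S)-3-methyl-3-[(3R,7S)-3,7,8-trimethyl-4-methylidenenon-8-en-1-yl]oxiran-2-yl}pentan-2-ol | CC(O)[C@H](Cl)CC[C@@H]1O[C@@]1(C)CC[C@@H](C)C(=C)CC[C@H](C)C(=C)C | intermediate
29 | (3R)-3-chloro-5-{(2S,3S)-3-methyl-3-[(3R,7S)-3,7,8-trimethyl-4-methylidenenon-8-en-1-yl]oxiran-2-yl}pentan-2-one | CC(=O)[C@H](Cl)CC[C@@H]1O[C@@]1(C)CC[C@@H](C)C(=C)CC[C@H](C)C(=C)C | intermediate
30 | [(3R,7R)-3,7,8-trimethyl-4-methylidenenon-8-en-1-yl]lithium | C=C(C)[C@H](C)CCC(=C)[C@H](C)CC[Li] | intermediate (not isolated)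
31 | bromo[(3R,7R)-3,7,8-trimethyl-4-methylidenenon-8-en-1-yl]magnesium | C=C(C)[C@H](C)CCC(=C)[C@H](C)CC[Mg]Br | intermediate (not isolated)
32 | (10S,11R)-chlorohydrin: the target with the O/C10/C11 oxirane replaced by C10–OH and C11–Cl | C=C(C)[C@H](C)CCC(=C)[C@H](C)CC[C@](C)(O)[C@H](Cl)CC[C@@H]1O[C@@]1(C)CC[C@@H](C)C(=C)CC[C@H](C)C(=C)C | intermediate (not isolated)
33 | (3R,7R,10S,11S,14S,15S,18R,22S)-10,11:14,15-diepoxy-2,3,7,10,15,18,22,23-octamethyl-6,19-dimethylidenetetracosa-1,23-diene | C=C(C)[C@H](C)CCC(=C)[C@H](C)CC[C@]1(C)O[C@H]1CC[C@@H]1O[C@@]1(C)CC[C@@H](C)C(=C)CC[C@H](C)C(=C)C | target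

**Step count.** 23 steps in total. The longest linear sequence is 13 steps (2, 6, 7, 8, 12, 13, 14, 18, 19, 20, 21, 22, 23).

**Steps most likely to fail**

1. Step 23 (key step). The basic organometallic may deprotonate C11 of the chloro ketone faster than it adds, which costs material and the C11 configuration, or the facial bias at C10 may be too low to be useful. The fallback replaces substrate-controlled addition by cross-coupling followed by catalyst-controlled epoxidation. It sets out from iodides 17 and 13, used as their Grignard reagents 23 and 31, and returns at 33. Commercial octa-2,6-diyne F1 would be hydrozirconated at both alkynes (Cp2Zr(H)Cl, THF, then I2) to give (2E,6E)-2,7-diiodoocta-2,6-diene F2 as the bis-vinyl iodide. Kumada coupling of an excess of F2 with 23 [PdCl2(dppf), Et2O–THF, 0 °C] should give the mono-coupled vinyl iodide (2E,6E,10R,14S)-2-iodo-7,10,14,15-tetramethyl-11-methylidenehexadeca-2,6,15-triene F3 after removal of unreacted diiodide. A second Kumada coupling of F3 with 31 would form C9–C10 with retention of alkene geometry and give the polyene (3R,7R,10E,14E,18R,22S)-2,3,7,10,15,18,22,23-octamethyl-6,19-dimethylidenetetracosa-1,10,14,23-tetraene F4 in which both trisubstituted alkenes are E. Double Shi epoxidation of F4 with the L-fructose-derived enantiomer of the Shi ketone (Oxone, K2CO3 buffer, MeCN–dimethoxymethane–H2O, 0 °C) should then give 33, since the dioxirane attacks the two trisubstituted alkenes faster than the four 1,1-disubstituted ones.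

2. Step 20. The phenol set free by the chlorinating agent may open the acid-labile trisubstituted oxirane, and the α-chloro aldehyde may lose configuration during handling, both on a late intermediate. The fallback installs both C–Cl stereocentres before any oxirane exists. It sets out from chlorohydrin 20 and iodide 17 and returns at 28. Silylation of 20 (TBSCl, imidazole, DMF) would give methyl (5R)-6-[(tert-butyldimethylsilyl)oxy]-5-chloroheptanoate F5 as a mixture of carbinol epimers. DIBAL-H at −78 °C would reduce it to the aldehyde (5R)-6-[(tert-butyldimethylsilyl)oxy]-5-chloroheptanal F6 without touching the chloride. α-Chlorination of this aldehyde as in step 15 should give (2R,5R)-6-[(tert-butyldimethylsilyl)oxy]-2,5-dichloroheptanal F7 under catalyst control. MeMgBr would convert it into (3R,6R)-7-[(tert-butyldimethylsilyl)oxy]-3,6-dichlorooctan-2-ol F8 and Dess–Martin oxidation would then give the ketone (3R,6R)-7-[(tert-butyldimethylsilyl)oxy]-3,6-dichlorooctan-2-one F9 in which the ketone end now plays the part of C15 and the silyloxy end that of C10. Cornforth addition of Grignard reagent 23 to this ketone under the conditions of step 18 would pass through (3R,6R,7S,10R,14S)-2-[(tert-butyldimethylsilyl)oxy]-3,6-dichloro-7,10,14,15-tetramethyl-11-methylidenehexadec-15-en-7-ol F10 as its magnesium alkoxide, which is not isolated. Only the alkoxide-bearing chlorohydrin can cyclise, so methanolic K2CO3 should close it to tert-butyl({(3R)-3-chloro-5-[(2S,3S)-3-methyl-3-((3R,7S)-3,7,8-trimethyl-4-methylidenenon-8-en-1-yl)oxiran-2-yl]pentan-2-yl}oxy)dimethylsilane F11 which is the silyl ether of 28. Desilylation with TBAF buffered by AcOH, so that the free chlorohydrin is never an alkoxide, should give 28.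

3. Step 10 (the same process threatens steps 4, 7 and 13, but there on small ketones whose products can be checked by chiral GC). The basic ylide may enolise the ketone toward the stereogenic α-carbon and so epimerise C3 of 11, giving a diastereomer that would be inseparable later. The fallback forms the 1,1-disubstituted alkene by cross-coupling to an enol triflate instead of methylenating the ketone. It sets out from hydroxy ketone 4 and iodide 6 and returns at 12. Silylation of 4 (TBSCl, imidazole) would give (R)-5-[(tert-butyldimethylsilyl)oxy]-3-methylpentan-2-one F12 as the open-chain ketone. Kinetic deprotonation at its methyl group (KHMDS, THF, −78 °C) and trapping with PhNTf2 should give (R)-5-[(tert-butyldimethylsilyl)oxy]-3-methylpent-1-en-2-yl trifluoromethanesulfonate F13 without touching the stereocentre. Alkyllithium 10, made from 6, would be transmetallated with MgBr2·OEt2 to bromo[(R)-3,4-dimethylpent-4-en-1-yl]magnesium F14 in Et2O. Iron-catalysed coupling of F14 with F13 [Fe(acac)3, THF–NMP, −30 °C] should give tert-butyldimethyl{[(3R,7R)-3,7,8-trimethyl-4-methylidenenon-8-en-1-yl]oxy}silane F15 as the silyl ether of 12, and TBAF then releases 12.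

**Further compounds**

F1 | step 23 | octa-2,6-diyne | CC#CCCC#CC
F2 | step 23 | (2E,6E)-2,7-diiodoocta-2,6-diene | C/C(I)=C\CC/C=C(\C)I
F3 | step 23 | (2E,6E,10R,14S)-2-iodo-7,10,14,15-tetramethyl-11-methylidenehexadeca-2,6,15-triene | C/C(I)=C\CC/C=C(\C)CC[C@@H](C)C(=C)CC[C@H](C)C(=C)C
F4 | step 23 | (3R,7R,10E,14E,18R,22S)-2,3,7,10,15,18,22,23-octamethyl-6,19-dimethylidenetetracosa-1,10,14,23-tetraene | C=C(C)[C@H](C)CCC(=C)[C@H](C)CC/C(C)=C/CC/C=C(\C)CC[C@@H](C)C(=C)CC[C@H](C)C(=C)C
F5 | step 20 | methyl (5R)-6-[(tert-butyldimethylsilyl)oxy]-5-chloroheptanoate | COC(=O)CCC[C@@H](Cl)C(C)O[Si](C)(C)C(C)(C)C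
F6 | step 20 | (5R)-6-[(tert-butyldimethylsilyl)oxy]-5-chloroheptanal | O=CCCC[C@@H](Cl)C(C)O[Si](C)(C)C(C)(C)C
F7 | step 20 | (2R,5R)-6-[(tert-butyldimethylsilyl)oxy]-2,5-dichloroheptanal | O=C[C@H](Cl)CC[C@@H](Cl)C(C)O[Si](C)(C)C(C)(C)C
F8 | step 20 | (3R,6R)-7-[(tert-butyldimethylsilyl)oxy]-3,6-dichlorooctan-2-ol | CC(O)[C@H](Cl)CC[C@@H](Cl)C(C)O[Si](C)(C)C(C)(C)C
F9 | step 20 | (3R,6R)-7-[(tert-butyldimethylsilyl)oxy]-3,6-dichlorooctan-2-one | CC(=O)[C@H](Cl)CC[C@@H](Cl)C(C)O[Si](C)(C)C(C)(C)C
F10 | step 20 | (3R,6R,7S,10R,14S)-2-[(tert-butyldimethylsilyl)oxy]-3,6-dichloro-7,10,14,15-tetramethyl-11-methylidenehexadec-15-en-7-ol | CC(O[Si](C)(C)C(C)(C)C)[C@H](Cl)CC[C@@H](Cl)[C@@](C)(O)CC[C@@H](C)C(=C)CC[C@H](C)C(=C)C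
F11 | step 20 | tert-butyl({(3R)-3-chloro-5-[(2S,3S)-3-methyl-3-((3R,7S)-3,7,8-trimethyl-4-methylidenenon-8-en-1-yl)oxiran-2-yl]pentan-2-yl}oxy)dimethylsilane | CC(O[Si](C)(C)C(C)(C)C)[C@H](Cl)CC[C@@H]1O[C@@]1(C)CC[C@@H](C)C(=C)CC[C@H](C)C(=C)C
F12 | step 10 | (R)-5-[(tert-butyldimethylsilyl)oxy]-3-methylpentan-2-one | CC(=O)[C@H](C)CCO[Si](C)(C)C(C)(C)C
F13 | step 10 | (R)-5-[(tert-butyldimethylsilyl)oxy]-3-methylpent-1-en-2-yl trifluoromethanesulfonate | C=C(OS(=O)(=O)C(F)(F)F)[C@H](C)CCO[Si](C)(C)C(C)(C)C
F14 | step 10 | bromo[(R)-3,4-dimethylpent-4-en-1-yl]magnesium | C=C(C)[C@H](C)CC[Mg]Br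
F15 | step 10 | tert-butyldimethyl{[(3R,7R)-3,7,8-trimethyl-4-methylidenenon-8-en-1-yl]oxy}silane | C=C(C)[C@H](C)CCC(=C)[C@H](C)CCO[Si](C)(C)C(C)(C)C
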